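| flask | solid substrate | partner | reagent | remark | time |
|---|---|---|---|---|---|
| midnight | 0.050 M | 0.018 M | 0.065 M | run made earlier |  |
| dusk | 0.050 M | 0.070 M | 0.065 M | run made earlier |  |
| dawn | 0.10 M | 0.035 M | 0.065 M | run made earlier |  |
| flask | 0.050 M | 0.0350 M | 0.0650 M |  | 12 h |

- amount of target at 12 h, in percent of the solid substrate charged
- concentration of starting material in solution at 12 h, in percent of saturation

- midnight (time / h: target / %, starting material / %): 2.00: 0.3, 4.4; 4.00: 3.6, 3.7; 6.00: 6.6, 4.8; 8.00: 10.1, 4.9; 10.0: 12.5, 4.6; 12.0: 16.0, 5.2
- dusk (time / h: target / %, starting material / %): 0.833: 0.5, 2.2; 2.50: 1.5, 5.4; 4.00: 2.8, 6.2; 6.00: 4.3, 6.9; 10.0: 5.9, 8.3; 12.0: 6.9, 8.4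
- dawn (time / h: target / %, starting material / %): 1.00: 0.1, 0.9; 2.00: 1.3, 1.7; 3.00: 1.0, 3.1; 6.00: 3.7, 3.2; 12.0: 7.8, 3.7

(readings scatter by 0.5 percentage points)

Read at 2.00 h, the midnight run shows 4.4% starting material and the dawn run 1.7%, but dawn carries twice the solid substrate, so put both on a molar scale. Then c(starting material) reads 0.00220 M at midnight and 0.00170 M at dawn, a gap of the size of the scatter, and the two runs differ in partner as well, so this row shows no doubling and says little more.

Now take the 12.0 h row. Dawn's 3.7% recounted on the flask's charge is 7.40%, between midnight's 5.2% and dusk's 8.4%, whose partner charges bracket the flask's.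

So these runs read as zero order in the solid charge. Dawn matches the flask in partner and in reagent, and its c(target) in that row reads 0.00780 M, which suggests a rule: carry this molar yield, percent times solid charge, between flasks at equal time, partner and reagent while solid is left. Your reckoning for the flask is therefore 15.6% target, give or take 1 percentage point.

The forecast puts target lower, at 13.5% (11% to 16%), and starting material at 62% (50% to 76%) of saturation, holding that “its doubled solid seems to dissolve faster, roughly as area”.

The flask gives 15.6% target and 71.3% of saturation.

    starting material + reagent → open intermediate (k = 10.0 /M/h)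
    reagent + partner → second intermediate (k = 12.0 /M/h)
    open intermediate + second intermediate → target (k = 36.0 /M/h)
    solid substrate ⇌ starting material, rate k4*(cs4 - [starting material]) while solid is left; crystals form when [starting material] > cs4 (solubility = 4.40 mM, k = 0.560 /h)
    second intermediate → side product (k = 0.0480 /h)

The dissolving rate in this scheme contains c(starting material) and no amount of solid, while solid is left. Dividing 0.00780 M by the flask's 0.050 M gives 15.6%. For the neighbouring flask with 0.030 M solid substrate, the same 0.00780 M gives 26.0%, and that flask holds 26.1% target.

The data were computed on assumed constants, and the scatter is random.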